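## Retrosynthetic overview

1. The angelate goes on last; a lipase frees the primary alcohol from a diacetate. The enone is unveiled late from a C6 silyl ether (oxidation, Saegusa–Ito dehydrogenation).
2. Seven-membered ring: ring-closing metathesis (C9=C10) of a diene, then hydrogenation.
3. Quaternary C1 and C11: glycolate Ireland–Claisen rearrangement with chirality transfer from an (S)-carbinol made by ketoreductase reduction of an ynone.
4. Cyclobutane and six-membered ring in one step: intramolecular vinylketene–alkene [2+2] of an acyclic acid, steered by a single silyloxy stereocenter (C6).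
5. That first stereocenter: catalytic asymmetric vinylogous Mukaiyama aldol of two achiral pieces. Ring order: cyclobutane plus six-membered ring, a temporary γ-lactone, then the seven-membered ring.

Assumption: the (R,R)-bisphosphoramide catalyst of step 5 directs attack to the Re face of aldehyde 6; if the sense is opposite, its mirror image is used.

Route numbering (used for locants and descriptors of all bicyclic and tricyclic compounds): cyclobutane C2–C3–C8–C7; six-ring bridge C3–C4(C13H3)–C5–C6–C7; seven-ring bridge C8(C14H3)–C9–C10–C11–C1(C12H3)(C15)–C2. The target is (1S,2R,3S,7S,8S,11R) with C4=C5, C6=O, C11–OAc and C15H2–O-angeloyl.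

Abbreviations: TBS = tert-butyldimethylsilyl, PMB = 4-methoxybenzyl, Bn = benzyl, TMS = trimethylsilyl.

## Route

Step 1
Reactants: 1 prop-2-yn-1-ol
Product: 3 (2E)-3-iodo-2-methylprop-2-en-1-ol, via alkenylalane 2 (not isolated)
Conditions: AlMe3 (3 equiv), Cp2ZrCl2 (0.25 equiv), CH2Cl2, 0 °C to rt; then I2, THF, −30 °C; aq. K2CO3
Reagents that add atoms: trimethylaluminium C[Al](C)C; iodine II
Why: Zirconium-catalysed Negishi carboalumination adds CH3 and Al syn across the alkyne (CH3 on the internal carbon) and iodinolysis goes with retention, so only the E iodide forms; no stereocenter.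

Step 2
Reactants: 3 (2E)-3-iodo-2-methylprop-2-en-1-ol
Product: 4 PMB ether of 3
Conditions: NaH, 4-methoxybenzyl chloride, Bu4NI (cat.), THF/DMF, 0 °C to rt
Reagents that add atoms: 4-methoxybenzyl chloride COc1ccc(CCl)cc1
Why: Williamson ether synthesis on the primary alkoxide; the vinyl iodide is inert and no stereocenter is involved.

Step 3
Reactants: 4 PMB ether of 3
Product: 6 (2E)-3-methyl-4-(PMB-oxy)but-2-enal, via vinyllithium 5 (not isolated)
Conditions: t-BuLi (2.1 equiv), Et2O, −78 °C; then DMF, −78 to 0 °C; aq. NH4Cl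
Reagents that add atoms: N,N-dimethylformamide CN(C)C=O
Why: Iodine–lithium exchange with retention of alkene geometry followed by formylation gives the E enal; no stereocenter.

Step 4
Reactants: 7 methyl 3-methylbut-2-enoate
Product: 9 silyl dienol ether of 7, via lithium dienolate 8 (not isolated)
Conditions: LiN(i-Pr)2, THF, −78 °C; then t-BuMe2SiCl, DMPU, −78 °C to rt
Reagents that add atoms: tert-butyldimethylsilyl chloride CC(C)(C)[Si](C)(C)Cl
Why: Kinetic γ-deprotonation to the extended enolate and O-silylation (silyl ketene acetal formation); no stereocenter.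

Step 5
Reactants: 6 (2E)-3-methyl-4-(PMB-oxy)but-2-enal; 9 silyl dienol ether
Product: 10 methyl (2E,5R,6E)-5-hydroxy-3,7-dimethyl-8-(PMB-oxy)octa-2,6-dienoate
Conditions: SiCl4 (1.1 equiv), (R,R)-bisphosphoramide catalyst of Denmark (pentane-1,5-diyl-linked bis[(R)-N,N'-dimethyl-1,1'-binaphthyl-2,2'-diamine phosphoramide], 5 mol %), i-Pr2NEt (10 mol %), CH2Cl2, −78 °C; aq. NaHCO3
Reagents that add atoms: none
Why: Catalytic enantioselective vinylogous Mukaiyama aldol (Lewis-base-activated SiCl4): the dienolate attacks through its γ-carbon on the Re face of the aldehyde inside the chiral phosphoramide–silicon complex, giving the E enoate and setting the first stereocenter (5R, later route C6) by asymmetric catalysis.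

Step 6
Reactants: 10 hydroxy ester
Product: 11 methyl (2E,5R,6E)-3,7-dimethyl-8-(PMB-oxy)-5-(TBS-oxy)octa-2,6-dienoate
Conditions: t-BuMe2SiOTf, 2,6-lutidine, CH2Cl2, −78 to 0 °C
Reagents that add atoms: tert-butyldimethylsilyl triflate CC(C)(C)[Si](C)(C)OS(=O)(=O)C(F)(F)F
Why: Silylation of the secondary allylic alcohol; the stereocenter is not touched.

Step 7
Reactants: 11 silyl ether ester
Product: 12 (2E,5R,6E)-3,7-dimethyl-8-(PMB-oxy)-5-(TBS-oxy)octa-2,6-dienoic acid
Conditions: LiOH·H2O, THF/MeOH/H2O, 40 °C; then 1 M HCl to pH 4, 0 °C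
Reagents that add atoms: lithium hydroxide [Li+].[OH-]
Why: Saponification of the methyl ester; hydroxide does not deprotonate the γ-position, so both alkene geometries and the stereocenter are kept.

Step 8
Reactants: 12 dienoic acid
Product: 15 bicyclic cyclobutanone (3S,6R,7S,8S), via acid chloride 13 (not isolated), via vinylketene 14 (not isolated)
Conditions: 1-chloro-N,N,2-trimethylprop-1-en-1-amine (Ghosez reagent), CH2Cl2, 0 °C to rt; then added over 6 h to Et3N (5 equiv), toluene, 110 °C, 0.005 M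
Reagents that add atoms: none
Why: Triethylamine turns the acid chloride into the vinylketene (1,4-elimination), which undergoes a thermal intramolecular ketene–alkene [2+2] cycloaddition (carbonyl carbon to C7, α-carbon to C8); addition is suprafacial on the E alkene (C14H3 syn to the three-carbon bridge, C9 anti) and occurs anti to the silyloxy group because A(1,3) strain holds the C6–H in the alkene plane, which sets C3, C7 and C8.

Step 9
Reactants: 15 bicyclic cyclobutanone
Product: 16 C4-methyl cyclobutanone (3S,4R,6R,7S,8S)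
Conditions: H2 (3 atm), RhCl(PPh3)3 (5 mol %), benzene/EtOH, rt
Reagents that add atoms: none
Why: Homogeneous hydrogenation of the exocyclic methylene from the face remote from the C14 methyl (as β-pinene gives cis-pinane) gives 4R without touching the PMB ether or the ketone; this center is erased again in step 29.

Step 10
Reactants: 16 C4-methyl cyclobutanone
Product: 17 methyl enol ether at C2 (E/Z mixture)
Conditions: (methoxymethyl)triphenylphosphonium chloride, KN(SiMe3)2, THF, 0 to 45 °C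
Reagents that add atoms: (methoxymethyl)triphenylphosphonium chloride COC[P+](c1ccccc1)(c1ccccc1)c1ccccc1.[Cl-]
Why: Wittig methoxymethylenation of the strained, non-enolizable cyclobutanone (both α-carbons are bridgeheads); no stereocenter is formed.

Step 11
Reactants: 17 methyl enol ether
Product: 19 C2 aldehyde (2R,3R,4R,6R,7S,8S), via C2-epimeric aldehyde 18 (not isolated)
Conditions: TsOH·H2O (10 mol %), acetone/H2O (10:1), rt; then DBU (0.3 equiv), CH2Cl2, rt
Reagents that add atoms: water O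
Why: Acid hydrolysis of the enol ether followed by base epimerisation through the enolate puts the formyl group in the thermodynamically preferred position anti to the C4–C6 bridge (the syn position is crowded by C5 and the C6 silyloxy group), which sets C2 (2R).

Step 12
Reactants: 19 C2 aldehyde
Product: 20 1,1-dibromoalkene
Conditions: CBr4, PPh3, CH2Cl2, 0 °C
Reagents that add atoms: carbon tetrabromide BrC(Br)(Br)Br
Why: Corey–Fuchs dibromo-olefination with a non-basic ylide, so the C2 center is not epimerised.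

Step 13
Reactants: 20 1,1-dibromoalkene
Product: 22 ynone, via lithium acetylide 21 (not isolated)
Conditions: n-BuLi (2.2 equiv), THF, −78 to 0 °C; then N-methoxy-N-methylacetamide, −78 to 0 °C; aq. NH4Cl
Reagents that add atoms: N-methoxy-N-methylacetamide CON(C)C(C)=O
Why: Second stage of the Corey–Fuchs sequence (bromine–lithium exchange and Fritsch–Buttenberg–Wiechell rearrangement) gives the acetylide, and Weinreb amide acylation stops at the ketone; no new stereocenter.

Step 14
Reactants: 22 ynone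
Product: 23 (S)-propargylic alcohol
Conditions: ketoreductase (Prelog-selective, NADPH-dependent), NADP+ (cat.), i-PrOH (10 vol %), phosphate buffer pH 7.0, 30 °C
Reagents that add atoms: none
Why: The ketoreductase transfers hydride from NADPH to the Re face of the methyl ketone (small methyl pocket, large alkynyl pocket), giving the S carbinol under catalyst control, independent of the chirality of the bicycle.

Step 15
Reactants: 23 (S)-propargylic alcohol
Product: 24 (2S,3Z)-allylic alcohol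
Conditions: MeMgBr (5 equiv), Fe(acac)3 (0.2 equiv), THF, 0 °C to rt; aq. NH4Cl
Reagents that add atoms: methylmagnesium bromide C[Mg]Br
Why: Alkoxide-directed iron-catalysed syn-carbomagnesiation puts CH3 on the distal alkyne carbon (C1) and magnesium on the proximal one in a five-membered chelate, so protonation gives only the Z alkene (C2 cis to the carbinol carbon); the carbinol center is untouched.

Step 16
Reactants: 24 (2S,3Z)-allylic alcohol; 25 (benzyloxy)acetic acid
Product: 26 allylic (benzyloxy)acetate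
Conditions: DCC, DMAP (cat.), CH2Cl2, 0 °C to rt
Reagents that add atoms: none
Why: Steglich esterification of the secondary alcohol with retention at the carbinol carbon.

Step 17
Reactants: 26 allylic (benzyloxy)acetate
Product: 29 rearranged acid (route 1R,11S), via silyl ketene acetal 27 (not isolated), via trimethylsilyl ester 28 (not isolated)
Conditions: LiN(SiMe3)2, Me3SiCl/Et3N, THF, −78 °C to rt, then 50 °C; 1 M HCl work-up
Reagents that add atoms: none
Why: Ireland–Claisen [3,3] rearrangement of the lithium-chelated Z silyl ketene acetal through a chair with the carbinol methyl equatorial: 1,3-chirality transfer from the S carbinol across the Z alkene sets quaternary C1, and the enolate geometry sets C11 (oxygen cis to C12H3), both controlled by the enzyme-made center and not by the remote core.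

Step 18
Reactants: 29 rearranged acid
Product: 32 γ-lactone (C9–OPMB), via aldehyde acid 30 (not isolated), via hydroxy acid 31 (not isolated)
Conditions: K2OsO4·2H2O (2 mol %), NaIO4 (4 equiv), 2,6-lutidine, dioxane/H2O, rt; then NaBH4, MeOH, 0 °C; then 1 M HCl to pH 3
Reagents that add atoms: sodium periodate [Na+].[O-]I(=O)(=O)=O (terminal oxidant; the C15 oxygen arrives through the osmium catalyst)
Why: Lemieux–Johnson cleavage of the only C=C bond gives the neopentyl aldehyde, borohydride reduces it and acid closes the γ-lactone, which masks C15–OH and C10 together; no stereocenter changes.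

Step 19
Reactants: 32 γ-lactone (C9–OPMB)
Product: 33 γ-lactone (C9–OH)
Conditions: DDQ, CH2Cl2/pH 7 buffer (10:1), 0 °C to rt
Reagents that add atoms: none
Why: Oxidative cleavage of the electron-rich PMB ether; the benzyl ether, lactone and silyl ether are inert.

Step 20
Reactants: 33 γ-lactone (C9–OH)
Product: 34 γ-lactone (C9 aldehyde)
Conditions: Dess–Martin periodinane, NaHCO3, CH2Cl2, rt
Reagents that add atoms: none
Why: Mild oxidation of the primary alcohol to a non-enolizable aldehyde on quaternary C8.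

Step 21
Reactants: 34 γ-lactone (C9 aldehyde)
Product: 35 γ-lactone (C8 vinyl)
Conditions: Zn, CH2Br2, TiCl4, THF/CH2Cl2, 0 °C to rt
Reagents that add atoms: dibromomethane BrCBr
Why: Takai–Lombardo methylenation is non-basic and selective for the aldehyde, so the lactone is untouched and C11 (α to the lactone) is not epimerised.

Step 22
Reactants: 35 γ-lactone (C8 vinyl)
Product: 36 lactol (anomer mixture)
Conditions: i-Bu2AlH (1.2 equiv), CH2Cl2, −78 °C; Rochelle salt
Reagents that add atoms: none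
Why: Partial reduction of the lactone stops at the lactol at low temperature.

Step 23
Reactants: 36 lactol
Product: 37 diene alcohol (route 1S,11R)
Conditions: Ph3PCH3Br, KOt-Bu, THF, 0 °C to rt
Reagents that add atoms: methyltriphenylphosphonium bromide C[P+](c1ccccc1)(c1ccccc1)c1ccccc1.[Br-]
Why: Wittig methylenation of the open hydroxy-aldehyde form gives the C10 vinyl group and frees C15–OH; there is no β-leaving group and C11 keeps its configuration.

Step 24
Reactants: 37 diene alcohol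
Product: 38 tricyclic cycloheptene (1S,2R,3R,4R,6R,7S,8S,11R)
Conditions: second-generation Grubbs catalyst RuCl2(=CHPh)(H2IMes)(PCy3) (10 mol %), toluene, 0.005 M, 80 °C
Reagents that add atoms: none
Why: Ring-closing olefin metathesis of the two vinyl groups held cis on C2 and C8 closes the seven-membered ring with loss of ethene; no new stereocenter.

Step 25
Reactants: 38 tricyclic cycloheptene
Product: 39 diol (C11–OH, C15–OH)
Conditions: H2 (4 atm), Pd(OH)2/C, EtOAc/EtOH, rt
Reagents that add atoms: none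
Why: Heterogeneous hydrogenation saturates C9=C10 and hydrogenolyses the benzyl ether in one operation; the silyl ether and all stereocenters stay.

Step 26
Reactants: 39 diol
Product: 40 diacetate
Conditions: Ac2O, DMAP (cat.), pyridine, rt to 40 °C
Reagents that add atoms: acetic anhydride CC(=O)OC(C)=O
Why: DMAP-catalysed acetylation of both hydroxyl groups with retention at C11.

Step 27
Reactants: 40 diacetate
Product: 41 C6 alcohol
Conditions: HF·pyridine, THF/pyridine, 0 °C to rt
Reagents that add atoms: none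
Why: Fluoride-mediated desilylation under mildly acidic conditions leaves both acetates in place.

Step 28
Reactants: 41 C6 alcohol
Product: 42 C6 ketone
Conditions: Dess–Martin periodinane, NaHCO3, CH2Cl2, rt
Reagents that add atoms: none
Why: Oxidation of the secondary alcohol; the control element at C6 has done its work and is removed.

Step 29
Reactants: 42 C6 ketone
Product: 44 enone diacetate (1S,2R,3S,7S,8S,11R), via silyl enol ether 43 (not isolated)
Conditions: Me3SiOTf, Et3N, CH2Cl2, 0 °C; then Pd(OAc)2 (1.1 equiv), MeCN, rt to 40 °C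
Reagents that add atoms: none
Why: Saegusa–Ito oxidation: enolisation is only possible toward C5 (C7 is a bridgehead) and β-hydride elimination of C4–H from the palladium enolate gives the C4=C5 enone, erasing the C4 center.

Step 30
Reactants: 44 enone diacetate
Product: 45 primary alcohol (C15–OH, C11–OAc)
Conditions: lipase from Burkholderia cepacia (immobilised), phosphate buffer pH 7.0/MTBE, 30 °C
Reagents that add atoms: none
Why: Lipase-catalysed regioselective ester hydrolysis: the serine hydrolase accepts the primary C15 acetate but not the secondary C11 acetate next to the quaternary carbon, and neutral pH spares the enone and avoids acetyl migration.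

Step 31
Reactants: 45 primary alcohol; 46 angelic acid
Product: 48 target CNP0374220.2, via mixed anhydride 47 (not isolated)
Conditions: 46, 2,4,6-trichlorobenzoyl chloride, Et3N, toluene, rt; filter; then 45, toluene, 80 °C
Reagents that add atoms: none
Why: Yamaguchi-type esterification through the mixed anhydride, run base-free in the acylation stage, acylates the neopentyl alcohol without Z-to-E isomerisation of the angelate and without 1,3-acetyl migration.

## Compound list

1 | prop-2-yn-1-ol | C#CCO | starting material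
2 | dimethylalumanyl (2E)-3-(dimethylalumanyl)-2-methylprop-2-en-1-olate (alkenylalane) | C/C(CO[Al](C)C)=C\[Al](C)C | intermediate
3 | (2E)-3-iodo-2-methylprop-2-en-1-ol | C/C(CO)=C\I | intermediate
4 | 1-({[(2E)-3-iodo-2-methylprop-2-en-1-yl]oxy}methyl)-4-methoxybenzene | C/C(COCc1ccc(OC)cc1)=C\I | intermediate
5 | [(1E)-2-methyl-3-(PMB-oxy)prop-1-en-1-yl]lithium | C/C(COCc1ccc(OC)cc1)=C\[Li] | intermediate
6 | (2E)-4-[(4-methoxybenzyl)oxy]-3-methylbut-2-enal | C/C(COCc1ccc(OC)cc1)=C\C=O | intermediate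
7 | methyl 3-methylbut-2-enoate | COC(=O)C=C(C)C | starting material
8 | lithium 1-methoxy-3-methylbuta-1,3-dien-1-olate | COC(O[Li])=CC(C)=C | intermediate
9 | tert-butyl[(1-methoxy-3-methylbuta-1,3-dien-1-yl)oxy]dimethylsilane (ketene acetal geometry not defined) | COC(O[Si](C)(C)C(C)(C)C)=CC(C)=C | intermediate
10 | methyl (2E,5R,6E)-5-hydroxy-8-[(4-methoxybenzyl)oxy]-3,7-dimethylocta-2,6-dienoate | COC(=O)/C=C(\C)C[C@@H](O)/C=C(\C)COCc1ccc(OC)cc1 | intermediate
11 | methyl (2E,5R,6E)-5-(TBS-oxy)-8-[(4-methoxybenzyl)oxy]-3,7-dimethylocta-2,6-dienoate | COC(=O)/C=C(\C)C[C@@H](O[Si](C)(C)C(C)(C)C)/C=C(\C)COCc1ccc(OC)cc1 | intermediate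
12 | (2E,5R,6E)-5-(TBS-oxy)-8-[(4-methoxybenzyl)oxy]-3,7-dimethylocta-2,6-dienoic acid | OC(=O)/C=C(\C)C[C@@H](O[Si](C)(C)C(C)(C)C)/C=C(\C)COCc1ccc(OC)cc1 | intermediate
13 | (2E,5R,6E)-acid chloride of 12 | ClC(=O)/C=C(\C)C[C@@H](O[Si](C)(C)C(C)(C)C)/C=C(\C)COCc1ccc(OC)cc1 | intermediate
14 | (5R,6E)-5-(TBS-oxy)-8-(PMB-oxy)-7-methyl-3-methylideneocta-1,6-dien-1-one (vinylketene) | O=C=CC(=C)C[C@@H](O[Si](C)(C)C(C)(C)C)/C=C(\C)COCc1ccc(OC)cc1 | intermediate
15 | (3S,6R,7S,8S)-bicyclo[3.1.1]heptane built from C2–C8: C2=O, C4=CH2, C6–OTBS (anti to the C8 bridge), C8 bearing C14H3 (syn to the C4–C6 bridge) and C9H2–OPMB | O=C2[C@H]3C(=C)C[C@@H](O[Si](C)(C)C(C)(C)C)[C@@H]2[C@@]3(C)COCc1ccc(OC)cc1 | intermediate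
16 | (3S,4R,6R,7S,8S)-analogue of 15 with C4–C13H3 (methyl syn to the C8 bridge) | O=C2[C@H]3[C@H](C)C[C@@H](O[Si](C)(C)C(C)(C)C)[C@@H]2[C@@]3(C)COCc1ccc(OC)cc1 | intermediate
17 | (3S,4R,6R,7R,8S)-C2=CH–OMe enol ether of 16 (E/Z mixture) | COC=C2[C@H]3[C@H](C)C[C@@H](O[Si](C)(C)C(C)(C)C)[C@@H]2[C@@]3(C)COCc1ccc(OC)cc1 | intermediate
18 | (2S,3R,4R,6R,7S,8S)-C2 carbaldehyde, CHO syn to the C4–C6 bridge | O=C[C@H]2[C@H]3[C@H](C)C[C@@H](O[Si](C)(C)C(C)(C)C)[C@@H]2[C@@]3(C)COCc1ccc(OC)cc1 | intermediate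
19 | (2R,3R,4R,6R,7S,8S)-C2 carbaldehyde, CHO (C1) anti to the C4–C6 bridge and cis to C9 | O=C[C@@H]2[C@H]3[C@H](C)C[C@@H](O[Si](C)(C)C(C)(C)C)[C@@H]2[C@@]3(C)COCc1ccc(OC)cc1 | intermediate
20 | C2-(2,2-dibromoethenyl) derivative, core as in 19 | BrC(Br)=C[C@@H]2[C@H]3[C@H](C)C[C@@H](O[Si](C)(C)C(C)(C)C)[C@@H]2[C@@]3(C)COCc1ccc(OC)cc1 | intermediate
21 | C2-(lithioethynyl) derivative, core as in 19 | [Li]C#C[C@@H]2[C@H]3[C@H](C)C[C@@H](O[Si](C)(C)C(C)(C)C)[C@@H]2[C@@]3(C)COCc1ccc(OC)cc1 | intermediate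
22 | 4-(bicyclic unit of 19, bonded through C2)but-3-yn-2-one | CC(=O)C#C[C@@H]2[C@H]3[C@H](C)C[C@@H](O[Si](C)(C)C(C)(C)C)[C@@H]2[C@@]3(C)COCc1ccc(OC)cc1 | intermediate
23 | (2S)-4-(bicyclic unit of 19)but-3-yn-2-ol | C[C@H](O)C#C[C@@H]2[C@H]3[C@H](C)C[C@@H](O[Si](C)(C)C(C)(C)C)[C@@H]2[C@@]3(C)COCc1ccc(OC)cc1 | intermediate
24 | (2S,3Z)-4-(bicyclic unit of 19)pent-3-en-2-ol | C[C@H](O)/C=C(/C)[C@@H]2[C@H]3[C@H](C)C[C@@H](O[Si](C)(C)C(C)(C)C)[C@@H]2[C@@]3(C)COCc1ccc(OC)cc1 | intermediate
25 | (benzyloxy)acetic acid | OC(=O)COCc1ccccc1 | starting material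
26 | (2S,3Z)-4-(bicyclic unit of 19)pent-3-en-2-yl (benzyloxy)acetate | C[C@H](OC(=O)COCc1ccccc1)/C=C(/C)[C@@H]2[C@H]3[C@H](C)C[C@@H](O[Si](C)(C)C(C)(C)C)[C@@H]2[C@@]3(C)COCc4ccc(OC)cc4 | intermediate
27 | (Z)-trimethylsilyl ketene acetal of 26 (OTMS cis to OBn) | C[C@H](O/C(=C/OCc1ccccc1)O[Si](C)(C)C)/C=C(/C)[C@@H]2[C@H]3[C@H](C)C[C@@H](O[Si](C)(C)C(C)(C)C)[C@@H]2[C@@]3(C)COCc4ccc(OC)cc4 | intermediate
28 | trimethylsilyl ester of 29 | C/C=C/[C@@](C)([C@H](OCc1ccccc1)C(=O)O[Si](C)(C)C)[C@@H]2[C@H]3[C@H](C)C[C@@H](O[Si](C)(C)C(C)(C)C)[C@@H]2[C@@]3(C)COCc4ccc(OC)cc4 | intermediate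
29 | (2S,3R,4E)-2-(benzyloxy)-3-methyl-3-(bicyclic unit of 19)hex-4-enoic acid (route 1R,11S) | C/C=C/[C@@](C)([C@H](OCc1ccccc1)C(=O)O)[C@@H]2[C@H]3[C@H](C)C[C@@H](O[Si](C)(C)C(C)(C)C)[C@@H]2[C@@]3(C)COCc4ccc(OC)cc4 | intermediate
30 | (2S,3R)-2-(benzyloxy)-3-methyl-4-oxo-3-(bicyclic unit of 19)butanoic acid | O=C[C@@](C)([C@H](OCc1ccccc1)C(=O)O)[C@@H]2[C@H]3[C@H](C)C[C@@H](O[Si](C)(C)C(C)(C)C)[C@@H]2[C@@]3(C)COCc4ccc(OC)cc4 | intermediate
31 | (2S,3S)-2-(benzyloxy)-4-hydroxy-3-methyl-3-(bicyclic unit of 19)butanoic acid | OC[C@@](C)([C@H](OCc1ccccc1)C(=O)O)[C@@H]2[C@H]3[C@H](C)C[C@@H](O[Si](C)(C)C(C)(C)C)[C@@H]2[C@@]3(C)COCc4ccc(OC)cc4 | intermediate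
32 | (3S,4S)-3-(benzyloxy)-4-methyl-4-(bicyclic unit of 19)oxolan-2-one (lactone C2 = C10, C3 = C11, C4 = C1, C5 = C15) | O=C5OC[C@](C)([C@@H]2[C@H]3[C@H](C)C[C@@H](O[Si](C)(C)C(C)(C)C)[C@@H]2[C@@]3(C)COCc4ccc(OC)cc4)[C@@H]5OCc1ccccc1 | intermediate
33 | lactone 32 with C9H2–OH in place of C9H2–OPMB | O=C5OC[C@](C)([C@@H]2[C@H]3[C@H](C)C[C@@H](O[Si](C)(C)C(C)(C)C)[C@@H]2[C@@]3(C)CO)[C@@H]5OCc1ccccc1 | intermediate
34 | lactone 32 with C9H=O on C8 | O=C5OC[C@](C)([C@@H]2[C@H]3[C@H](C)C[C@@H](O[Si](C)(C)C(C)(C)C)[C@@H]2[C@@]3(C)C=O)[C@@H]5OCc1ccccc1 | intermediate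
35 | lactone 32 with a vinyl group (C9H=CH2) on C8 | O=C5OC[C@](C)([C@@H]2[C@H]3[C@H](C)C[C@@H](O[Si](C)(C)C(C)(C)C)[C@@H]2[C@@]3(C)C=C)[C@@H]5OCc1ccccc1 | intermediate
36 | lactol of 35 (C10 anomer mixture) | OC5OC[C@](C)([C@@H]2[C@H]3[C@H](C)C[C@@H](O[Si](C)(C)C(C)(C)C)[C@@H]2[C@@]3(C)C=C)[C@@H]5OCc1ccccc1 | intermediate
37 | (2S,3R)-3-(benzyloxy)-2-methyl-2-(bicyclic unit of 19 with vinyl on C8)pent-4-en-1-ol (route 1S,11R) | OC[C@@](C)([C@H](OCc1ccccc1)C=C)[C@@H]2[C@H]3[C@H](C)C[C@@H](O[Si](C)(C)C(C)(C)C)[C@@H]2[C@@]3(C)C=C | intermediate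
38 | (1S,2R,3R,4R,6R,7S,8S,11R)-tricycle: C9=C10, C11–OBn, C15H2–OH, C6–OTBS, C4–CH3 | OC[C@]1(C)[C@@H]2[C@H]3[C@H](C)C[C@@H](O[Si](C)(C)C(C)(C)C)[C@@H]2[C@@]3(C)C=C[C@H]1OCc4ccccc4 | intermediate
39 | (1S,2R,3R,4R,6R,7S,8S,11R)-tricyclic diol: C11–OH, C15H2–OH, C6–OTBS | OC[C@]1(C)[C@@H]2[C@H]3[C@H](C)C[C@@H](O[Si](C)(C)C(C)(C)C)[C@@H]2[C@@]3(C)CC[C@H]1O | intermediate
40 | (1S,2R,3R,4R,6R,7S,8S,11R)-diacetate of 39 | CC(=O)OC[C@]1(C)[C@@H]2[C@H]3[C@H](C)C[C@@H](O[Si](C)(C)C(C)(C)C)[C@@H]2[C@@]3(C)CC[C@H]1OC(C)=O | intermediate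
41 | (1S,2R,3R,4R,6R,7S,8S,11R)-diacetate with free C6–OH | CC(=O)OC[C@]1(C)[C@@H]2[C@H]3[C@H](C)C[C@@H](O)[C@@H]2[C@@]3(C)CC[C@H]1OC(C)=O | intermediate
42 | (1S,2R,3R,4R,7S,8S,11R)-diacetate with C6=O | CC(=O)OC[C@]1(C)[C@@H]2[C@H]3[C@H](C)CC(=O)[C@@H]2[C@@]3(C)CC[C@H]1OC(C)=O | intermediate
43 | (1S,2R,3R,4S,7S,8S,11R)-C5=C6 trimethylsilyl enol ether of 42 | CC(=O)OC[C@]1(C)[C@@H]2[C@H]3[C@H](C)C=C(O[Si](C)(C)C)[C@@H]2[C@@]3(C)CC[C@H]1OC(C)=O | intermediate
44 | (1S,2R,3S,7S,8S,11R)-enone diacetate: C4=C5, C6=O, C11–OAc, C15H2–OAc | CC(=O)OC[C@]1(C)[C@@H]2[C@H]3C(C)=CC(=O)[C@@H]2[C@@]3(C)CC[C@H]1OC(C)=O | intermediate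
45 | (1S,2R,3S,7S,8S,11R)-enone with C11–OAc and free C15H2–OH | OC[C@]1(C)[C@@H]2[C@H]3C(C)=CC(=O)[C@@H]2[C@@]3(C)CC[C@H]1OC(C)=O | intermediate
46 | angelic acid, (2Z)-2-methylbut-2-enoic acid | C/C=C(/C)C(=O)O | starting material
47 | (2Z)-2-methylbut-2-enoic 2,4,6-trichlorobenzoic anhydride | C/C=C(/C)C(=O)OC(=O)c1c(Cl)cc(Cl)cc1Cl | intermediate
48 | CNP0374220.2: (1S,2R,3S,7S,8S,11R)-tricyclic enone with C11–OAc and C15H2–O–(2Z)-2-methylbut-2-enoyl | C/C=C(/C)C(=O)OC[C@]1(C)[C@@H]2[C@H]3C(C)=CC(=O)[C@@H]2[C@@]3(C)CC[C@H]1OC(C)=O | target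

## Totals and risks

Total step count: 31. Longest linear sequence: 30 steps (1 to 48 through steps 1–3 and 5–31; step 4 is the one-step side branch).

The three steps most likely to fail:

Step 8, the ketene [2+2]. The alkene carries two allylic oxygens and is a weak partner for the ketene. The fallback uses a more electrophilic keteniminium ion and sets out from 11. Asymmetric copper hydride conjugate reduction (Cu(OAc)2, the DTBM-SEGPHOS enantiomer that gives 3R, polymethylhydrosiloxane, t-BuOH, toluene) gives methyl (3R,5R,6E)-5-(TBS-oxy)-8-(PMB-oxy)-3,7-dimethyloct-6-enoate F1. Aminolysis with pyrrolidine and AlMe3 in toluene gives the pyrrolidine amide F2. Tf2O and 2,4,6-collidine in 1,2-dichloroethane at 80 °C give the keteniminium triflate F3, which closes by the same intramolecular [2+2] (same A(1,3) control) to the cyclobutaniminium triflate F4. Aqueous NaHCO3 hydrolysis gives 16, where the fallback comes back to the route; step 9 is then not needed.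

Step 15, the iron-catalysed carbomagnesiation. The alkyne carbon that must take the methyl group sits next to a hindered cyclobutane carbon. The fallback builds the same Z alkene by cuprate addition and sets out from 20. n-BuLi and then methyl chloroformate give the methyl ynoate F5. Me2CuLi in THF at −78 °C with a cold methanol quench (syn addition) gives the methyl (2Z)-3-(bicyclic unit)but-2-enoate F6. MeNH(OMe)·HCl with i-PrMgCl gives the Weinreb amide F7, and MeMgBr gives the (3Z)-pent-3-en-2-one F8. The same Prelog-selective ketoreductase reduces F8 to 24, where the fallback comes back to the route.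

Step 24, the ring-closing metathesis. Both alkenes are hindered (one on quaternary C8, one next to quaternary C1), so initiation may be slow. The fallback is a relay metathesis and sets out from 34. Wittig reaction with the ylide from hex-5-enyltriphenylphosphonium bromide and NaN(SiMe3)2 (THF, −78 °C, inverse addition) gives the lactone with a (1Z)-hepta-1,6-dienyl group on C8, F9. i-Bu2AlH gives the lactol F10, and Ph3P=CH2 gives the triene alcohol F11. With the second-generation Grubbs catalyst, ruthenium loads on the unhindered terminal alkene, expels cyclopentene and is delivered to C9, which then closes onto the C10 vinyl group to give 38, where the fallback comes back to the route.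

## Further compounds

F1 | step 8 | methyl (3R,5R,6E)-5-(TBS-oxy)-8-[(4-methoxybenzyl)oxy]-3,7-dimethyloct-6-enoate | COC(=O)C[C@H](C)C[C@@H](O[Si](C)(C)C(C)(C)C)/C=C(\C)COCc1ccc(OC)cc1
F2 | step 8 | 1-[(3R,5R,6E)-5-(TBS-oxy)-8-[(4-methoxybenzyl)oxy]-3,7-dimethyloct-6-enoyl]pyrrolidine | O=C(C[C@H](C)C[C@@H](O[Si](C)(C)C(C)(C)C)/C=C(\C)COCc1ccc(OC)cc1)N2CCCC2
F3 | step 8 | 1-[(3R,5R,6E)-5-(TBS-oxy)-8-(PMB-oxy)-3,7-dimethylocta-1,6-dien-1-ylidene]pyrrolidin-1-ium trifluoromethanesulfonate (keteniminium salt) | C1CC[N+](C1)=C=C[C@H](C)C[C@@H](O[Si](C)(C)C(C)(C)C)/C=C(\C)COCc2ccc(OC)cc2.[O-]S(=O)(=O)C(F)(F)F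
F4 | step 8 | (3S,4R,6R,7R,8S)-C2 pyrrolidin-1-ium-1-ylidene analogue of 16, trifluoromethanesulfonate (cyclobutaniminium salt) | C1CC[N+](C1)=C2[C@H]3[C@H](C)C[C@@H](O[Si](C)(C)C(C)(C)C)[C@@H]2[C@@]3(C)COCc4ccc(OC)cc4.[O-]S(=O)(=O)C(F)(F)F
F5 | step 15 | methyl 3-(bicyclic unit of 19)prop-2-ynoate | COC(=O)C#C[C@@H]2[C@H]3[C@H](C)C[C@@H](O[Si](C)(C)C(C)(C)C)[C@@H]2[C@@]3(C)COCc1ccc(OC)cc1
F6 | step 15 | methyl (2Z)-3-(bicyclic unit of 19)but-2-enoate | COC(=O)/C=C(/C)[C@@H]2[C@H]3[C@H](C)C[C@@H](O[Si](C)(C)C(C)(C)C)[C@@H]2[C@@]3(C)COCc1ccc(OC)cc1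
F7 | step 15 | (2Z)-N-methoxy-N-methyl-3-(bicyclic unit of 19)but-2-enamide | CON(C)C(=O)/C=C(/C)[C@@H]2[C@H]3[C@H](C)C[C@@H](O[Si](C)(C)C(C)(C)C)[C@@H]2[C@@]3(C)COCc1ccc(OC)cc1
F8 | step 15 | (3Z)-4-(bicyclic unit of 19)pent-3-en-2-one | CC(=O)/C=C(/C)[C@@H]2[C@H]3[C@H](C)C[C@@H](O[Si](C)(C)C(C)(C)C)[C@@H]2[C@@]3(C)COCc1ccc(OC)cc1
F9 | step 24 | lactone 32 with a (1Z)-hepta-1,6-dien-1-yl group on C8 in place of C9H2–OPMB | O=C5OC[C@](C)([C@@H]2[C@H]3[C@H](C)C[C@@H](O[Si](C)(C)C(C)(C)C)[C@@H]2[C@@]3(C)/C=C\CCCC=C)[C@@H]5OCc1ccccc1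
F10 | step 24 | lactol of F9 (C10 anomer mixture) | OC5OC[C@](C)([C@@H]2[C@H]3[C@H](C)C[C@@H](O[Si](C)(C)C(C)(C)C)[C@@H]2[C@@]3(C)/C=C\CCCC=C)[C@@H]5OCc1ccccc1
F11 | step 24 | (2S,3R)-3-(benzyloxy)-2-methyl-2-(bicyclic unit with (1Z)-hepta-1,6-dien-1-yl on C8)pent-4-en-1-ol | OC[C@@](C)([C@H](OCc1ccccc1)C=C)[C@@H]2[C@H]3[C@H](C)C[C@@H](O[Si](C)(C)C(C)(C)C)[C@@H]2[C@@]3(C)/C=C\CCCC=C
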